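Ring B of the naphthoquinone is disconnected at C6–C7. An alkyne C5≡C6 on C4a and a 1,1-diarylpropene C7=C8 on C8a of a 1,2,4-trimethoxybenzene (ring A) are joined by cationic gold in one 6-endo-dig cycloisomerisation. This closes and aromatises ring B with the aryl (C8), methyl (C7) and benzyl (C6) substituents already in place. The step exploits C8: sitting between ring A and the electron-rich guaiacyl ring C, it stabilises the cation formed when C7 attacks C6. The precursor is an ortho-alkynyl 1,1-diarylpropene with benzyl-protected phenols. Oxidative demethylation of ring A and debenzylation then deliver larreantin.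

Key step: step 9

Remark: atom labels C1–C8a follow the naphthalene numbering of the target; ring A = C1–C4, C4a, C8a; ring B = C4a–C8a; ring C = aryl on C8; ring D = aryl of the C6 benzyl group.
Assumption: 4-benzyloxy-3-methoxybenzaldehyde (4) and 4-benzyloxy-3-methoxybenzyl alcohol (15) are bought as such, both being catalogue compounds derived from vanillin.
Remark: the Wittig step is expected to give both alkene isomers, so 14, 17 and 18 are carried as E/Z mixtures (E isomer drawn); the geometry disappears in step 9.

Step 1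
Reactants: 1 2,4,5-trimethoxybenzoic acid
Product: 3 N,N-diethyl-2,4,5-trimethoxybenzamide, via acid chloride 2 (not isolated)
Conditions: (COCl)2, cat. DMF, CH2Cl2, 0 °C → rt; evaporate; Et2NH, Et3N, CH2Cl2, 0 °C → rt
Reagents that add atoms: diethylamine, CCNCC
Why: Acid chloride formation followed by Schotten–Baumann-type amidation is routine for electron-rich benzoic acids and installs the tertiary amide that directs the next metalation.

Step 2
Reactants: 3 N,N-diethyl-2,4,5-trimethoxybenzamide; 4 4-benzyloxy-3-methoxybenzaldehyde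
Product: 7 racemic 3-(4-benzyloxy-3-methoxyphenyl)-4,5,7-trimethoxy-2-benzofuran-1(3H)-one, via aryllithium 5 (not isolated), via hydroxy amide 6 (not isolated)
Conditions: s-BuLi, TMEDA, THF, −78 °C; 4, −78 °C → rt; H2O; crude, TsOH·H2O (1.2 equiv), toluene, 80 °C
Reagents that add atoms: none
Why: Directed ortho-metalation should work because the amide and the 5-methoxy group of the benzamide jointly direct s-BuLi to position 6 between them, the aryllithium adds to the aldehyde, and acid-promoted lactonisation of the hydroxy amide expels diethylamine to give the phthalide, whose new stereocentre forms racemic and is erased in step 5.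

Step 3
Reactants: 7 racemic 3-(4-benzyloxy-3-methoxyphenyl)-4,5,7-trimethoxy-2-benzofuran-1(3H)-one
Product: 8 3-(4-benzyloxy-3-methoxyphenyl)-4,5,7-trimethoxy-1,3-dihydro-2-benzofuran-1-ol (lactol, mixture of racemic diastereomers)
Conditions: i-Bu2AlH (1.2 equiv), CH2Cl2, −78 °C; aqueous potassium sodium tartrate
Reagents that add atoms: none
Why: Half-reduction of a lactone with DIBAL-H at low temperature stops at the tetrahedral aluminate and gives the lactol on work-up, and its anomeric configuration is irrelevant because the ring opens in step 4.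

Step 4
Reactants: 8 3-(4-benzyloxy-3-methoxyphenyl)-4,5,7-trimethoxy-1,3-dihydro-2-benzofuran-1-ol
Product: 10 racemic (4-benzyloxy-3-methoxyphenyl)(2-ethynyl-3,5,6-trimethoxyphenyl)methanol, via hydroxy aldehyde 9 (not isolated)
Conditions: dimethyl (1-diazo-2-oxopropyl)phosphonate, K2CO3, MeOH–THF, 0 °C → rt
Reagents that add atoms: dimethyl (1-diazo-2-oxopropyl)phosphonate (Ohira–Bestmann reagent), COP(=O)(OC)C(=[N+]=[N-])C(C)=O
Why: In the Ohira–Bestmann variant of the Seyferth–Gilbert homologation the lactol reacts through its open hydroxy aldehyde form, which the diazomethylphosphonate anion generated in situ converts into the terminal alkyne (former lactone carbon = C5, new carbon = C6).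

Step 5
Reactants: 10 racemic (4-benzyloxy-3-methoxyphenyl)(2-ethynyl-3,5,6-trimethoxyphenyl)methanol
Product: 11 (4-benzyloxy-3-methoxyphenyl)(2-ethynyl-3,5,6-trimethoxyphenyl)methanone
Conditions: Dess–Martin periodinane, CH2Cl2, 0 °C → rt
Reagents that add atoms: none
Why: Dess–Martin oxidation of a doubly benzylic secondary alcohol to the diaryl ketone is fast under near-neutral conditions and leaves the terminal alkyne, the methyl ethers and the benzyl ether untouched.

Step 6
Reactants: 11 (4-benzyloxy-3-methoxyphenyl)(2-ethynyl-3,5,6-trimethoxyphenyl)methanone; 12 ethyltriphenylphosphonium bromide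
Product: 14 1-[1-(4-benzyloxy-3-methoxyphenyl)prop-1-en-1-yl]-2-ethynyl-3,5,6-trimethoxybenzene as an E/Z mixture, via phosphorus ylide 13 (not isolated)
Conditions: 12 (3 equiv), KN(SiMe3)2 (2.8 equiv), THF, 0 °C; then 11, rt → 60 °C
Reagents that add atoms: none
Why: Wittig olefination of the diaryl ketone with the non-stabilised ethylidene ylide should give the 1,1-diarylpropene, a slight deficit of base keeping the terminal alkyne protonated and the alkene geometry needing no control because C7 becomes an aromatic carbon in step 9.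

Step 7
Reactants: 15 4-benzyloxy-3-methoxybenzyl alcohol
Product: 16 4-benzyloxy-3-methoxybenzyl bromide
Conditions: PBr3 (0.4 equiv), Et2O, 0 °C; used without storage
Reagents that add atoms: phosphorus tribromide, BrP(Br)Br
Why: Substitution of an electron-rich benzylic alcohol by bromide through its phosphite ester is a standard, fast conversion.

Step 8
Reactants: 14 1-[1-(4-benzyloxy-3-methoxyphenyl)prop-1-en-1-yl]-2-ethynyl-3,5,6-trimethoxybenzene; 16 4-benzyloxy-3-methoxybenzyl bromide
Product: 18 1-[1-(4-benzyloxy-3-methoxyphenyl)prop-1-en-1-yl]-2-[3-(4-benzyloxy-3-methoxyphenyl)prop-1-yn-1-yl]-3,5,6-trimethoxybenzene as an E/Z mixture, via alkynylmagnesium bromide 17 (not isolated)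
Conditions: EtMgBr (1.05 equiv), THF, 0 → 40 °C; CuBr·SMe2 (10 mol %, monovalent copper); 16 (1.2 equiv), THF, 50 °C
Reagents that add atoms: none
Why: Copper-catalysed sp–sp3 coupling of an alkynyl Grignard reagent with a benzylic bromide is the classical route to 1,3-diarylpropynes, and the absence of amine or alkoxide base should prevent isomerisation of the doubly activated propargylic CH2 to an allene.

Step 9
Reactants: 18 1-[1-(4-benzyloxy-3-methoxyphenyl)prop-1-en-1-yl]-2-[3-(4-benzyloxy-3-methoxyphenyl)prop-1-yn-1-yl]-3,5,6-trimethoxybenzene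
Product: 19 8-(4-benzyloxy-3-methoxyphenyl)-6-[(4-benzyloxy-3-methoxyphenyl)methyl]-1,2,4-trimethoxy-7-methylnaphthalene
Conditions: Ph3PAuNTf2 (5 mol %, monovalent gold), CH2Cl2, rt
Reagents that add atoms: none
Why: Cationic gold π-coordinates the C5≡C6 alkyne and the 1,1-diarylalkene attacks C6 through C7, because this places the developing positive charge on C8, where ring A and the para-alkoxy-substituted ring C both delocalise it. Loss of the C7 proton followed by protodeauration of the C5–Au bond gives the fully aromatic ring B and returns the catalyst. The closest known reaction type is the gold- or platinum-catalysed 6-endo-dig cycloisomerisation of ortho-alkynyl α-substituted styrenes to naphthalenes. Ring B closes in the 6-endo-dig mode by forming C6–C7; no stereocentre is created, and both alkene isomers converge because C7 keeps its methyl group and loses its proton. The step needs 6-endo closure to win over 5-exo closure (C7 to C5, which would end in a non-aromatic benzofulvene) and over attack of the arenes on the alkyne. This should be secured by the direct path to an aromatic ring, by the higher nucleophilicity of the diarylalkene relative to ring C, and by the 5-endo geometry that ring D would need.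

Step 10
Reactants: 19 8-(4-benzyloxy-3-methoxyphenyl)-6-[(4-benzyloxy-3-methoxyphenyl)methyl]-1,2,4-trimethoxy-7-methylnaphthalene
Product: 20 8-(4-benzyloxy-3-methoxyphenyl)-6-[(4-benzyloxy-3-methoxyphenyl)methyl]-2-methoxy-7-methylnaphthalene-1,4-dione
Conditions: (NH4)2Ce(NO3)6 (2.5 equiv), MeCN–H2O, 0 °C
Reagents that add atoms: water, O
Why: In this oxidative demethylation tetravalent cerium oxidises the most electron-rich ring, the 1,2,4-trimethoxy ring A, to its radical cation, water adds at C1 and C4 and two molecules of methanol leave to give the para-quinone that keeps the C2 methoxy group, while the benzyl-protected guaiacyl rings of higher oxidation potential should remain intact.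

Step 11
Reactants: 20 8-(4-benzyloxy-3-methoxyphenyl)-6-[(4-benzyloxy-3-methoxyphenyl)methyl]-2-methoxy-7-methylnaphthalene-1,4-dione
Product: 22 larreantin, via hydroquinone 21 (not isolated)
Conditions: H2 (1 atm), 10% Pd/C, EtOAc–MeOH, rt; filter; stir under air
Reagents that add atoms: none
Why: Catalytic hydrogenolysis cleaves both benzyl aryl ethers and reduces the quinone to the hydroquinone, which autoxidises back to the quinone in air, while the diarylmethane CH2 and the methyl ethers are inert.

Compound list
1 | 2,4,5-trimethoxybenzoic acid | COc1cc(OC)c(C(=O)O)cc1OC | starting material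
2 | 2,4,5-trimethoxybenzoyl chloride | COc1cc(OC)c(C(=O)Cl)cc1OC | intermediate
3 | N,N-diethyl-2,4,5-trimethoxybenzamide | CCN(CC)C(=O)c1cc(OC)c(OC)cc1OC | intermediate
4 | 4-benzyloxy-3-methoxybenzaldehyde (O-benzylvanillin) | O=Cc1ccc(OCc2ccccc2)c(OC)c1 | starting material
5 | N,N-diethyl-2-lithio-3,4,6-trimethoxybenzamide (aryllithium) | [Li]c1c(C(=O)N(CC)CC)c(OC)cc(OC)c1OC | intermediate
6 | racemic N,N-diethyl-2-[(4-benzyloxy-3-methoxyphenyl)(hydroxy)methyl]-3,4,6-trimethoxybenzamide (hydroxy amide) | CCN(CC)C(=O)c1c(OC)cc(OC)c(OC)c1C(O)c1ccc(OCc2ccccc2)c(OC)c1 | intermediate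
7 | racemic 3-(4-benzyloxy-3-methoxyphenyl)-4,5,7-trimethoxy-2-benzofuran-1(3H)-one (phthalide) | COc1cc(OC)c2c(c1OC)C(c1ccc(OCc3ccccc3)c(OC)c1)OC2=O | intermediate
8 | 3-(4-benzyloxy-3-methoxyphenyl)-4,5,7-trimethoxy-1,3-dihydro-2-benzofuran-1-ol (lactol, mixture of racemic diastereomers) | COc1cc(OC)c2c(c1OC)C(c1ccc(OCc3ccccc3)c(OC)c1)OC2O | intermediate
9 | racemic 2-[(4-benzyloxy-3-methoxyphenyl)(hydroxy)methyl]-3,4,6-trimethoxybenzaldehyde (open form of 8) | O=Cc1c(OC)cc(OC)c(OC)c1C(O)c1ccc(OCc2ccccc2)c(OC)c1 | intermediate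
10 | racemic (4-benzyloxy-3-methoxyphenyl)(2-ethynyl-3,5,6-trimethoxyphenyl)methanol | C#Cc1c(OC)cc(OC)c(OC)c1C(O)c1ccc(OCc2ccccc2)c(OC)c1 | intermediate
11 | (4-benzyloxy-3-methoxyphenyl)(2-ethynyl-3,5,6-trimethoxyphenyl)methanone | C#Cc1c(OC)cc(OC)c(OC)c1C(=O)c1ccc(OCc2ccccc2)c(OC)c1 | intermediate
12 | ethyltriphenylphosphonium bromide | CC[P+](c1ccccc1)(c1ccccc1)c1ccccc1.[Br-] | starting material
13 | ethylidenetriphenylphosphorane (phosphorus ylide) | CC=P(c1ccccc1)(c1ccccc1)c1ccccc1 | intermediate
14 | 1-[1-(4-benzyloxy-3-methoxyphenyl)prop-1-en-1-yl]-2-ethynyl-3,5,6-trimethoxybenzene, E/Z mixture (E drawn) | C#Cc1c(OC)cc(OC)c(OC)c1/C(=C/C)c1ccc(OCc2ccccc2)c(OC)c1 | intermediate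
15 | 4-benzyloxy-3-methoxybenzyl alcohol | OCc1ccc(OCc2ccccc2)c(OC)c1 | starting material
16 | 4-benzyloxy-3-methoxybenzyl bromide | BrCc1ccc(OCc2ccccc2)c(OC)c1 | intermediate
17 | bromomagnesium acetylide of 14, E/Z mixture (E drawn) | Br[Mg]C#Cc1c(OC)cc(OC)c(OC)c1/C(=C/C)c1ccc(OCc2ccccc2)c(OC)c1 | intermediate
18 | 1-[1-(4-benzyloxy-3-methoxyphenyl)prop-1-en-1-yl]-2-[3-(4-benzyloxy-3-methoxyphenyl)prop-1-yn-1-yl]-3,5,6-trimethoxybenzene, E/Z mixture (E drawn) | COc1cc(OC)c(C#CCc2ccc(OCc3ccccc3)c(OC)c2)c(/C(=C/C)c2ccc(OCc3ccccc3)c(OC)c2)c1OC | intermediate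
19 | 8-(4-benzyloxy-3-methoxyphenyl)-6-[(4-benzyloxy-3-methoxyphenyl)methyl]-1,2,4-trimethoxy-7-methylnaphthalene | COc1cc(OC)c2cc(Cc3ccc(OCc4ccccc4)c(OC)c3)c(C)c(-c3ccc(OCc4ccccc4)c(OC)c3)c2c1OC | intermediate
20 | 8-(4-benzyloxy-3-methoxyphenyl)-6-[(4-benzyloxy-3-methoxyphenyl)methyl]-2-methoxy-7-methylnaphthalene-1,4-dione | COC1=CC(=O)c2cc(Cc3ccc(OCc4ccccc4)c(OC)c3)c(C)c(-c3ccc(OCc4ccccc4)c(OC)c3)c2C1=O | intermediate
21 | 8-(4-hydroxy-3-methoxyphenyl)-6-[(4-hydroxy-3-methoxyphenyl)methyl]-2-methoxy-7-methylnaphthalene-1,4-diol (hydroquinone) | COc1cc(O)c2cc(Cc3ccc(O)c(OC)c3)c(C)c(-c3ccc(O)c(OC)c3)c2c1O | intermediate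
22 | larreantin, 8-(4-hydroxy-3-methoxyphenyl)-6-[(4-hydroxy-3-methoxyphenyl)methyl]-2-methoxy-7-methylnaphthalene-1,4-dione | COC1=CC(=O)c2cc(Cc3ccc(O)c(OC)c3)c(C)c(-c3ccc(O)c(OC)c3)c2C1=O | target

Total step count: 11. Longest linear sequence: 10 steps (steps 1–6 and 8–11, from 1); step 7 is a one-step side branch.

Steps most likely to fail

Step 9. The gold-activated alkyne may be attacked at C5 instead of C6 (5-exo closure), ring C may add to the alkyne, or the catalyst may be diverted into isomerising the propargylic CH2 to an allene, so that turnover to the naphthalene stalls. The fallback replaces π-acid catalysis by a stoichiometric halonium electrophile and sets out from 18. I2 and NaHCO3 in MeCN at rt should induce an electrophilic iodocyclisation along the same C7-to-C6 path, a known way of closing benzenoid rings onto aryl alkynes, and give 8-(4-benzyloxy-3-methoxyphenyl)-6-[(4-benzyloxy-3-methoxyphenyl)methyl]-5-iodo-1,2,4-trimethoxy-7-methylnaphthalene F1. Iodine–lithium exchange (n-BuLi, THF, −78 °C) and a methanol quench then return the route to 19.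

Step 6. Addition of the ylide to a hindered, electron-rich diaryl ketone may be too slow, and partial deprotonation of the terminal alkyne may lead to acetylide addition to the ketone instead of olefination. The fallback builds the alkene by addition and elimination and sets out from 11. EtMgBr (3 equiv, the first consumed by the alkyne C–H) with anhydrous CeCl3 in THF at −78 → 0 °C should add to the carbonyl group and give racemic 1-(4-benzyloxy-3-methoxyphenyl)-1-(2-ethynyl-3,5,6-trimethoxyphenyl)propan-1-ol F2. Acid-catalysed E1 dehydration of this tertiary diaryl carbinol (cat. TsOH·H2O, toluene, 50 °C) comes back to the route at 14.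

Step 10. The oxidative demethylation may partly take the ortho course, losing the C1 and C2 methyl groups, so that a 1,2-quinone forms beside or instead of the 1,4-quinone. The fallback makes the outcome independent of this regiochemistry and sets out from 19. The crude oxidation mixture, then expected to contain 20 together with 8-(4-benzyloxy-3-methoxyphenyl)-6-[(4-benzyloxy-3-methoxyphenyl)methyl]-4-methoxy-7-methylnaphthalene-1,2-dione F3, is hydrolysed without separation (aqueous NaOH, THF, rt; then HCl). Both vinylogous esters should give the same 8-(4-benzyloxy-3-methoxyphenyl)-6-[(4-benzyloxy-3-methoxyphenyl)methyl]-2-hydroxy-7-methylnaphthalene-1,4-dione F4. Acid-catalysed etherification with methanol (MeOH, HCl, reflux), which for 2-hydroxy-1,4-naphthoquinones gives the 2-methoxy-1,4-quinone, returns to 20.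

Further compounds
F1 | step 9 | 8-(4-benzyloxy-3-methoxyphenyl)-6-[(4-benzyloxy-3-methoxyphenyl)methyl]-5-iodo-1,2,4-trimethoxy-7-methylnaphthalene | COc1cc(OC)c2c(I)c(Cc3ccc(OCc4ccccc4)c(OC)c3)c(C)c(-c3ccc(OCc4ccccc4)c(OC)c3)c2c1OC
F2 | step 6 | racemic 1-(4-benzyloxy-3-methoxyphenyl)-1-(2-ethynyl-3,5,6-trimethoxyphenyl)propan-1-ol | CCC(O)(c1ccc(OCc2ccccc2)c(OC)c1)c1c(OC)c(OC)cc(OC)c1C#C
F3 | step 10 | 8-(4-benzyloxy-3-methoxyphenyl)-6-[(4-benzyloxy-3-methoxyphenyl)methyl]-4-methoxy-7-methylnaphthalene-1,2-dione | COC1=CC(=O)C(=O)c2c1cc(Cc3ccc(OCc4ccccc4)c(OC)c3)c(C)c2-c5ccc(OCc6ccccc6)c(OC)c5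
F4 | step 10 | 8-(4-benzyloxy-3-methoxyphenyl)-6-[(4-benzyloxy-3-methoxyphenyl)methyl]-2-hydroxy-7-methylnaphthalene-1,4-dione | OC1=CC(=O)c2cc(Cc3ccc(OCc4ccccc4)c(OC)c3)c(C)c(-c3ccc(OCc4ccccc4)c(OC)c3)c2C1=O
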